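## The problem

Diplotrin A (18) is 2',5'-dihydroxy-3,7,8,4'-tetramethoxyflavone: a benzopyranone (rings A and C) with methoxy groups at C3, C7 and C8, joined through C2–C1' to a ring B that is a 4'-O-methylated hydroquinone. It has no stereocentre, so nothing has to be controlled in space; the centres that appear on the way (C2, C3, C4) are transient and none has to direct another. What must be solved is placement and oxidation level: six oxygens on two benzene rings, four as methyl ethers and two as free phenols, and a ring C that ends as C2=C3(OMe)–C4=O. The C2–C1' bond is flanked by the 2'-oxygen and the C3 oxygen, so attaching ring B to a finished pyranone is crowded and best avoided. The sensitive part is ring B: with O2' and O5' free it is a hydroquinone that air, base or any oxidant turns into a quinone, so both oxygens must stay masked until the last step, by groups that come off beside four methyl ethers; the pyranone is also opened by strong nucleophiles at C2. The feature that opens the structure is that C2 carries both O1 and ring B, while C4a is the only hydrogen-bearing ortho carbon of the 2,3-dimethoxyphenol unit in ring A (the other ortho carbon, C8, holds a methoxy group). A 1-arylpropargyl ether of that phenol therefore already contains C2, C3 and C4 with ring B attached, and a sigmatropic shift from oxygen can deliver C4 only to C4a.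

## Retrosynthesis

**18 ⇒ 17.** The two O–CH2Ph bonds at O2' and O5' are cut last. A late selective demethylation of a fully methylated flavone has no handle in this molecule. Acyl or silyl groups would not survive, taken together, the Grignard addition, the 180 °C rearrangement and the basic methylation. Benzyl ethers survive all of these, and their removal by hydrogenolysis is neutral and reductive, which suits a product that is an air-sensitive hydroquinone. The forward step must leave the pyranone and four methyl ethers untouched.

**17 ⇒ 16.** The O–CH3 bond at C3 is cut. This is the only methyl ether that does not come from a commercial arene. Flavonol 16 has a single free hydroxyl, so the methylation has no selectivity question.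

**16 ⇒ 13 ⇒ 12.** The C3–O and C4–O bonds are taken back, through flavan-3,4-diol 13, to the C3=C4 double bond of flavene 12. The neighbouring option, hydroxylating C3 of a finished flavone, needs a strong base or an electrophilic oxidant on a hindered, electron-rich enol ether. Here one dihydroxylation places oxygen on both carbons, and oxidation of both carbinols gives 3,4-dione 15, a tautomer of flavonol 16. The forward steps ask only for a syn-dihydroxylation of either face and an oxidant that does not cleave the glycol.

**12 ⇒ 8 (key disconnection).** The C4–C4a bond is cut and O1–C2 is moved back to the open-chain ether, which gives the 1-arylpropargyl aryl ether 8. Cutting C2–C1' instead would require aryl addition to a crowded chromenylium or chromone carbon. Cutting C4–C4a as an acylation would need a regioselective Friedel–Crafts reaction on a ring with three donor groups. The sigmatropic route needs no halide and no directing group, because the ortho carbon is chosen by the substitution pattern itself. Ether 8 has one ring fewer and is made of two arenes and a three-carbon unit. The forward reaction must run a [3,3] shift, enolisation, a 1,5-hydrogen shift and an oxa-6π closure in one operation, without ionising the benzylic, propargylic C–O bond.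

**8 ⇒ 6 + 7.** The bond between the phenol oxygen (later O1) and the propargylic carbon (later C2) is cut. Alkylating the phenoxide of 7 with a 1-arylpropargyl halide is the obvious neighbour, but such halides of so electron-rich a ring ionise and isomerise to allenes. Activating alcohol 6 in the flask under Mitsunobu conditions avoids isolating any such electrophile. 2,3-Dimethoxyphenol 7 is commercial.

**6 ⇒ 4 + 5.** The C2–C3 bond is cut, which is an addition of ethynylmagnesium bromide 5 to aldehyde 4. The reverse polarity, an aryl metal of ring B added to a three-carbon ynal, would need a metalated arene and a far less stable aldehyde. The new carbinol centre needs no control.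

**4 ⇒ 2 ⇒ 1.** The C1'–CHO bond and the two benzyl ether bonds are cut. In 2 the position para to the methoxy group and ortho to a benzyloxy group is the most activated and least hindered, as in other 1,2,4-trialkoxybenzenes. A Vilsmeier formylation therefore sets the 2',5'-dioxygen-4'-methoxy pattern of ring B from commercial 2-methoxyhydroquinone 1 without any blocking group.

## Roads not taken

**Alternative 1: Dötz benzannulation of ring B.** The cut runs through ring B itself: C1'–C2', C2'–C3' and C5'–C6' are opened. This leads back to 2-ethynyl-3,7,8-trimethoxychromen-4-one A1 and to the alkenylcarbene complex pentacarbonyl[methoxy(1-methoxyvinyl)carbene]chromium A2, of formula (CO)5Cr=C(OMe)C(OMe)=CH2, one carbonyl ligand of A2 supplying the sixth ring carbon. In the forward step A1 and A2 would combine, with insertion of that ligand, to 2-(2-hydroxy-4,5-dimethoxyphenyl)-3,7,8-trimethoxychromen-4-one A3.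

- Merits: ring C would carry its 3-methoxy group and C4 carbonyl from the start, so no oxidation steps follow the key step. In that respect it is better than the chosen plan, which spends four steps after the rearrangement. The benzannulation also puts the new hydroxyl ortho to the chromone, where the target has O2'.
- Weak points: A3 is not the target but its 5'-O-methyl ether, because the carbene carbon of A2 brings its own methoxy group to C5'. Removing one of five methyl ethers, with nothing to tell O5' from O4', is an unsolved end-game. A carbene with a removable alkoxy group would be a different and less accessible reagent. The alkyne of A1 is conjugated to the pyranone and electron-poor, a poor partner for this reaction. A1 needs a multi-step synthesis of its own, and A2 is a stoichiometric chromium reagent.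
- Comparison: the chosen plan sets against the better oxidation economy of this road an end-game with no selectivity question: methylation of the only free hydroxyl, then hydrogenolysis.

**Alternative 2: one-carbon ring expansion of a benzofuranone.** The cut removes C3 from between C2 and C4. This leads back to the silyl enol ether tert-butyl({2-[2,5-bis(benzyloxy)-4-methoxyphenyl]-6,7-dimethoxy-1-benzofuran-3-yl}oxy)dimethylsilane A4. In the forward step dibromocarbene A5, made in the flask from the haloform and an alkoxide base, would add to the enol ether double bond of A4. The dibromocyclopropane would open with loss of bromide and the silyl group, so the furan grows into the pyranone of 2-[2,5-bis(benzyloxy)-4-methoxyphenyl]-3-bromo-7,8-dimethoxychromen-4-one A6.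

- Merits: the C4 carbonyl and the C2=C3 double bond arrive in one step at the right oxidation level, with a handle at C3. This is more direct than the flavene–diol–dione path of the chosen plan.
- Weak points: turning C3–Br of A6 into C3–OMe has no dependable solution. Methoxide attacks chromones at C2 and opens or contracts the ring. A metal-catalysed C–O coupling would have to act on a tetrasubstituted vinyl bromide next to the 2'-benzyloxy aryl group. A5 must add to a tetrasubstituted, hindered alkene in strong base. The ketone from which A4 is silylated is an easily oxidised 2-aryl ketone that needs several steps itself.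
- Comparison: the step counts are similar. The chosen plan has one demanding step. This road has two, the addition of A5 and the bromide-to-oxygen exchange, and the second sits at the very point where the chosen plan uses a routine alkene dihydroxylation.

**Alternative 3: carbonylative annulation of ring C.** The cut takes out C4a–C4, C4–C3 and O1–C2. This leads back to 6-iodo-2,3-dimethoxyphenol A7, 1,4-bis(benzyloxy)-2-ethynyl-5-methoxybenzene A8 and carbon monoxide A9. In the forward step a palladium-catalysed carbonylative coupling of A7, A8 and A9 in a secondary amine, followed by 6-endo closure of the phenol onto the ynone, would give 2-[2,5-bis(benzyloxy)-4-methoxyphenyl]-7,8-dimethoxychromen-4-one A10.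

- Merits: this is the most convergent road. It forms three bonds in one step, reaches the flavone oxidation level directly, and the reaction type is established for flavones. A8 is one homologation step from aldehyde 4. In convergence and in the precedent of its ring-forming step it is at least the equal of the chosen plan, and its longest linear sequence would be shorter.
- Weak points: A10 has no oxygen at C3. Reaching flavonol 16 would need a C3 hydroxylation of an electron-rich flavone beside the hindered ring B, by deprotonation and borate oxidation or by a dioxirane. A7 cannot be made by simple iodination of 7, since the position para to the hydroxyl competes; it needs protection, directed ortho-metalation and deprotection. The 5-exo closure to an aurone competes with the 6-endo closure, and A9 is a toxic gas that has to be handled under pressure or from a surrogate.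
- Comparison: against the convergence of this road the chosen plan sets a C3 oxygen that is built in rather than added. The rearrangement leaves a C3=C4 alkene, so C3–O and C4=O both come from it. The chosen plan also needs neither the halogenated phenol A7 nor the gas A9.

Key step: step 5

## Route

Assumption: compounds 6, 8 and 12–15 are racemic and 9–11 are transient; each SMILES shows one enantiomer where a centre is defined, and since 18 has no stereocentre none of this needs control.

Step 1
Reactants: 1 2-methoxyhydroquinone (2-methoxybenzene-1,4-diol)
Product: 2 1,4-bis(benzyloxy)-2-methoxybenzene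
Conditions: BnBr, K2CO3, DMF, 60 °C, N2
Reagents that add atoms: benzyl bromide, BrCc1ccccc1
Why: Williamson ether synthesis; both phenoxides are alkylated by the benzylic bromide, under nitrogen because the hydroquinone anion is air-sensitive. Benzyl is chosen because it survives POCl3, the Grignard reagent, 180 °C, OsO4, IBX and carbonate base, and is removed at the end without touching methyl ethers.

Step 2
Reactants: 2 1,4-bis(benzyloxy)-2-methoxybenzene
Product: 4 2,5-bis(benzyloxy)-4-methoxybenzaldehyde, via aryl iminium chloride 3 (not isolated)
Conditions: POCl3, DMF, 0 → 75 °C; then ice–H2O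
Reagents that add atoms: N,N-dimethylformamide, CN(C)C=O; water, O
Why: Vilsmeier–Haack formylation; the chloroiminium ion attacks the carbon para to the methoxy group and ortho to a benzyloxy group, the most activated and unhindered position of a 1,2,4-trialkoxybenzene. Hydrolysis of iminium salt 3 gives the aldehyde.

Step 3
Reactants: 4 2,5-bis(benzyloxy)-4-methoxybenzaldehyde; 5 ethynylmagnesium bromide
Product: 6 rac-1-[2,5-bis(benzyloxy)-4-methoxyphenyl]prop-2-yn-1-ol
Conditions: HC≡CMgBr, THF, 0 °C → rt; then sat. aq NH4Cl
Reagents that add atoms: none
Why: Grignard addition of an alkynyl nucleophile to an aryl aldehyde; the carbinol centre forms without control and is racemic, which is immaterial. The acid-sensitive alcohol is worked up without acid and used promptly.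

Step 4
Reactants: 6 rac-1-[2,5-bis(benzyloxy)-4-methoxyphenyl]prop-2-yn-1-ol; 7 2,3-dimethoxyphenol
Product: 8 rac-1,4-bis(benzyloxy)-2-[1-(2,3-dimethoxyphenoxy)prop-2-yn-1-yl]-5-methoxybenzene
Conditions: PPh3, DIAD, THF, 0 °C → rt
Reagents that add atoms: none
Why: Mitsunobu etherification; the phenol (pKa about 10) protonates the PPh3–DIAD betaine and its phenoxide displaces the oxyphosphonium group at the secondary carbinol carbon, with inversion that is immaterial for a racemate. The carbinol carbon has no β-hydrogen, so elimination cannot compete.

Step 5
Reactants: 8 rac-1,4-bis(benzyloxy)-2-[1-(2,3-dimethoxyphenoxy)prop-2-yn-1-yl]-5-methoxybenzene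
Product: 12 rac-2-[2,5-bis(benzyloxy)-4-methoxyphenyl]-7,8-dimethoxy-2H-chromene, via allenyl dienone 9 (not isolated), via allenylphenol 10 (not isolated), via ortho-quinone methide 11 (not isolated)
Conditions: PhNEt2 (degassed), 180 °C, Ar
Reagents that add atoms: none
Why: This is the aryl propargyl ether Claisen cascade, the standard thermal route from such ethers to 2H-chromenes and the same sequence by which 1-aryl- and 1,1-diarylpropargyl aryl ethers give 2-aryl-2H-chromenes and naphthopyrans. A concerted [3,3] shift joins the alkyne terminus to the only hydrogen-bearing ortho carbon (C4–C4a) and breaks O1–C2, giving dienone 9, which enolises to allenylphenol 10. A 1,5-hydrogen shift from the phenol O–H to the central allene carbon then gives the vinyl ortho-quinone methide 11. Ring C closes by a thermally allowed, disrotatory oxa-6π electrocyclisation that re-forms O1–C2 and restores the aromaticity of ring A. The selectivity needed is regiochemical: a shift to the methoxy-bearing ortho carbon gives a dienone that cannot enolise and can only revert, so the 2,3-dimethoxy pattern funnels the material through C4a. C2 is rebuilt from the planar 11 with no control element, so 12 is racemic, which is harmless because C2 becomes sp2 in step 7. The aryl group on the propargylic carbon should lower the barrier of the [3,3] shift, and the basic solvent suppresses acid-catalysed ionisation of the benzylic, propargylic C–O bond.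

Step 6
Reactants: 12 rac-2-[2,5-bis(benzyloxy)-4-methoxyphenyl]-7,8-dimethoxy-2H-chromene
Product: 13 rac-(2R,3S,4S)-2-[2,5-bis(benzyloxy)-4-methoxyphenyl]-7,8-dimethoxy-3,4-dihydro-2H-chromene-3,4-diol (2,3-trans-3,4-cis)
Conditions: OsO4 (cat.), NMO, acetone–H2O, rt
Reagents that add atoms: osmium tetroxide, O=[Os](=O)(=O)=O; N-methylmorpholine N-oxide, C[N+]1([O-])CCOCC1; water, O
Why: Catalytic OsO4 syn-dihydroxylation of the styrene-type C3=C4 bond, a known conversion of flav-3-enes into flavan-3,4-diols. The reagent should add to the face away from the C2 aryl group, giving the 2,3-trans-3,4-cis diol; this relative configuration is set by C2 and is not needed later.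

Step 7
Reactants: 13 rac-(2R,3S,4S)-2-[2,5-bis(benzyloxy)-4-methoxyphenyl]-7,8-dimethoxy-3,4-dihydro-2H-chromene-3,4-diol
Product: 16 2-[2,5-bis(benzyloxy)-4-methoxyphenyl]-3-hydroxy-7,8-dimethoxy-4H-chromen-4-one, via hydroxy ketone 14 (not isolated), via chromane-3,4-dione 15 (not isolated)
Conditions: IBX, DMSO, rt → 45 °C
Reagents that add atoms: none
Why: IBX oxidises 1,2-diols to 1,2-dicarbonyl compounds without cleaving the C–C bond; the benzylic C4 carbinol should go first (14), but either order leads to dione 15. Enolisation of 15 through C2–H gives the aromatic 3-hydroxypyranone 16 and removes all three stereocentres.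

Step 8
Reactants: 16 2-[2,5-bis(benzyloxy)-4-methoxyphenyl]-3-hydroxy-7,8-dimethoxy-4H-chromen-4-one
Product: 17 2-[2,5-bis(benzyloxy)-4-methoxyphenyl]-3,7,8-trimethoxy-4H-chromen-4-one
Conditions: MeI, K2CO3, DMF, rt
Reagents that add atoms: iodomethane, CI
Why: Williamson O-methylation of the only free hydroxyl, the acidic 3-OH of a flavonol, a routine conversion of flavonols into 3-methyl ethers.

Step 9
Reactants: 17 2-[2,5-bis(benzyloxy)-4-methoxyphenyl]-3,7,8-trimethoxy-4H-chromen-4-one
Product: 18 diplotrin A, 2-(2,5-dihydroxy-4-methoxyphenyl)-3,7,8-trimethoxy-4H-chromen-4-one
Conditions: H2 (1 atm), 10% Pd/C, EtOAc–MeOH, rt; filtration and concentration under Ar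
Reagents that add atoms: none
Why: Catalytic hydrogenolysis of aryl benzyl ethers; methyl ethers and the tetrasubstituted C2=C3 bond of the pyranone are inert at one atmosphere. The reducing medium keeps the freed hydroquinone from oxidising.

## Compound list

1 | 2-methoxyhydroquinone (2-methoxybenzene-1,4-diol) | COc1cc(O)ccc1O | starting material
2 | 1,4-bis(benzyloxy)-2-methoxybenzene | COc1cc(OCc2ccccc2)ccc1OCc1ccccc1 | intermediate
3 | N-[2,5-bis(benzyloxy)-4-methoxybenzylidene]-N-methylmethanaminium chloride (formed in the flask, not isolated) | C[N+](C)=Cc1cc(OCc2ccccc2)c(OC)cc1OCc1ccccc1.[Cl-] | intermediate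
4 | 2,5-bis(benzyloxy)-4-methoxybenzaldehyde | COc1cc(OCc2ccccc2)c(C=O)cc1OCc1ccccc1 | intermediate
5 | ethynylmagnesium bromide | C#C[Mg]Br | starting material
6 | rac-1-[2,5-bis(benzyloxy)-4-methoxyphenyl]prop-2-yn-1-ol ((S) enantiomer drawn) | C#C[C@H](O)c1cc(OCc2ccccc2)c(OC)cc1OCc1ccccc1 | intermediate
7 | 2,3-dimethoxyphenol | COc1cccc(O)c1OC | starting material
8 | rac-1,4-bis(benzyloxy)-2-[1-(2,3-dimethoxyphenoxy)prop-2-yn-1-yl]-5-methoxybenzene ((R) enantiomer drawn) | C#C[C@@H](Oc1cccc(OC)c1OC)c1cc(OCc2ccccc2)c(OC)cc1OCc1ccccc1 | intermediate
9 | 6-{3-[2,5-bis(benzyloxy)-4-methoxyphenyl]propa-1,2-dien-1-yl}-2,3-dimethoxycyclohexa-2,4-dien-1-one (not isolated; transient mixture, ring centre and allene axis undefined) | O=C1C(OC)=C(OC)C=CC1C=C=Cc1cc(OCc2ccccc2)c(OC)cc1OCc1ccccc1 | intermediate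
10 | 6-{3-[2,5-bis(benzyloxy)-4-methoxyphenyl]propa-1,2-dien-1-yl}-2,3-dimethoxyphenol (not isolated; racemic allene, axis undefined) | COc1ccc(C=C=Cc2cc(OCc3ccccc3)c(OC)cc2OCc2ccccc2)c(O)c1OC | intermediate
11 | (6Z)-6-{(2Z)-3-[2,5-bis(benzyloxy)-4-methoxyphenyl]prop-2-en-1-ylidene}-2,3-dimethoxycyclohexa-2,4-dien-1-one (not isolated; either geometry of the side-chain C=C can close) | O=C1C(OC)=C(OC)C=C/C1=C/C=C\c1cc(OCc2ccccc2)c(OC)cc1OCc1ccccc1 | intermediate
12 | rac-2-[2,5-bis(benzyloxy)-4-methoxyphenyl]-7,8-dimethoxy-2H-chromene ((S) enantiomer drawn) | COc1ccc2c(c1OC)O[C@H](c1cc(OCc3ccccc3)c(OC)cc1OCc1ccccc1)C=C2 | intermediate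
13 | rac-(2R,3S,4S)-2-[2,5-bis(benzyloxy)-4-methoxyphenyl]-7,8-dimethoxy-3,4-dihydro-2H-chromene-3,4-diol (2,3-trans-3,4-cis; C2 drawn as in 12, its descriptor changes because C3 now outranks the aryl group) | COc1ccc2c(c1OC)O[C@H](c1cc(OCc3ccccc3)c(OC)cc1OCc1ccccc1)[C@@H](O)[C@H]2O | intermediate
14 | rac-(2R,3R)-2-[2,5-bis(benzyloxy)-4-methoxyphenyl]-3-hydroxy-7,8-dimethoxy-2,3-dihydro-4H-chromen-4-one (2,3-trans; not isolated) | COc1ccc2c(c1OC)O[C@H](c1cc(OCc3ccccc3)c(OC)cc1OCc1ccccc1)[C@@H](O)C2=O | intermediate
15 | 2-[2,5-bis(benzyloxy)-4-methoxyphenyl]-7,8-dimethoxy-2H-chromene-3,4-dione (not isolated; racemic and labile at C2, (2R) drawn) | COc1ccc2c(c1OC)O[C@H](c1cc(OCc3ccccc3)c(OC)cc1OCc1ccccc1)C(=O)C2=O | intermediate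
16 | 2-[2,5-bis(benzyloxy)-4-methoxyphenyl]-3-hydroxy-7,8-dimethoxy-4H-chromen-4-one | COc1ccc2c(=O)c(O)c(-c3cc(OCc4ccccc4)c(OC)cc3OCc3ccccc3)oc2c1OC | intermediate
17 | 2-[2,5-bis(benzyloxy)-4-methoxyphenyl]-3,7,8-trimethoxy-4H-chromen-4-one | COc1ccc2c(=O)c(OC)c(-c3cc(OCc4ccccc4)c(OC)cc3OCc3ccccc3)oc2c1OC | intermediate
18 | diplotrin A, 2-(2,5-dihydroxy-4-methoxyphenyl)-3,7,8-trimethoxy-4H-chromen-4-one | COc1cc(O)c(-c2oc3c(OC)c(OC)ccc3c(=O)c2OC)cc1O | target

## Step count and risks

Total: 9 steps. Longest linear sequence: 9 steps (1 → 18); compounds 5 and 7 are bought.

**Step 5 (key step).** The most likely failure is heterolysis of the benzylic, propargylic C–O bond at 180 °C, favoured by the electron-rich ring B, so that the phenol is alkylated at carbon or the material oligomerises before the [3,3] shift. Next in likelihood are closure of allenylphenol 10 through oxygen onto the central allene carbon, which leads to a benzofuran, and thermal ring-opening of the product on long heating. The fallback sets out from ether 8 and returns at flavene 12 by a different bond-forming event. A cationic gold phosphine complex, Ph3PAuNTf2, in CH2Cl2 at room temperature should activate the alkyne for 6-endo-dig hydroarylation by the free ortho carbon, which is also para to the future C7 methoxy group. C4–C4a then forms directly and O1–C2 is never broken. This cycloisomerisation of aryl propargyl ethers to 2H-chromenes is known and makes no new compound.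

**Step 4.** The most likely failure is ionisation of the oxyphosphonium intermediate to a stabilised cation. The cation is then captured at a ring carbon of the phenol, at the hydrazide nitrogen or at the alkyne terminus (allenyl ether), and the hindered phenol converts slowly. The fallback sets out from alcohol 6. Acetylation (Ac2O, Et3N, DMAP) gives 1-[2,5-bis(benzyloxy)-4-methoxyphenyl]prop-2-yn-1-yl acetate F1. A copper-catalysed propargylic substitution with phenol 7 (CuOTf·0.5C6H6, a pybox ligand, iPr2NEt) then proceeds through a copper allenylidene, which the terminal alkyne makes possible, and returns to the route at ether 8.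

**Step 7.** The most likely failures are cleavage of the C3–C4 glycol, arrest at the ketol stage, and further oxidation of the electron-rich flavonol by the iodine reagent. The fallback gives up the diol and sets out from aldehyde 4. Claisen–Schmidt condensation with 1-(2-hydroxy-3,4-dimethoxyphenyl)ethanone F2 (KOH, EtOH) gives (E)-3-[2,5-bis(benzyloxy)-4-methoxyphenyl]-1-(2-hydroxy-3,4-dimethoxyphenyl)prop-2-en-1-one F3. Algar–Flynn–Oyamada oxidation (H2O2, NaOH, MeOH) closes ring C with the C3 hydroxyl in place and returns to the route at flavonol 16. The ketone ring has no substituent ortho to the acyl group other than the hydroxyl, which favours the flavonol over the aurone.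

**Step 9.** The most likely failure is air oxidation of the freed methoxyhydroquinone to the quinone during filtration and concentration. Less likely are slow cleavage of the hindered 2'-benzyl ether and saturation of C2=C3 on forcing. The fallback sets out from 17 and returns at 18 without hydrogen: BCl3 with pentamethylbenzene as cation scavenger in CH2Cl2 at −78 °C, followed by a reducing aqueous work-up with Na2S2O4. This is a Lewis-acid debenzylation that at low temperature should spare the methyl ethers, and it makes no new compound.

## Further compounds

F0 | step 5 | none | none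
F1 | step 4 | rac-1-[2,5-bis(benzyloxy)-4-methoxyphenyl]prop-2-yn-1-yl acetate ((S) enantiomer drawn) | C#C[C@H](OC(C)=O)c1cc(OCc2ccccc2)c(OC)cc1OCc1ccccc1
F2 | step 7 | 1-(2-hydroxy-3,4-dimethoxyphenyl)ethanone | CC(=O)c1ccc(OC)c(OC)c1O
F3 | step 7 | (E)-3-[2,5-bis(benzyloxy)-4-methoxyphenyl]-1-(2-hydroxy-3,4-dimethoxyphenyl)prop-2-en-1-one | COc1ccc(C(=O)/C=C/c2cc(OCc3ccccc3)c(OC)cc2OCc2ccccc2)c(O)c1OC
F0 | step 9 | none | none
A1 | alternative 1 | 2-ethynyl-3,7,8-trimethoxychromen-4-one | C#Cc1oc2c(OC)c(OC)ccc2c(=O)c1OC
A2 | alternative 1 | pentacarbonyl[methoxy(1-methoxyvinyl)carbene]chromium | COC(C(=C)OC)=[Cr](=C=O)(=C=O)(=C=O)(=C=O)=C=O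
A3 | alternative 1 | 2-(2-hydroxy-4,5-dimethoxyphenyl)-3,7,8-trimethoxychromen-4-one | COc1cc(O)c(-c2oc3c(OC)c(OC)ccc3c(=O)c2OC)cc1OC
A4 | alternative 2 | tert-butyl({2-[2,5-bis(benzyloxy)-4-methoxyphenyl]-6,7-dimethoxy-1-benzofuran-3-yl}oxy)dimethylsilane | COc1ccc2c(O[Si](C)(C)C(C)(C)C)c(-c3cc(OCc4ccccc4)c(OC)cc3OCc3ccccc3)oc2c1OC
A5 | alternative 2 | dibromocarbene | Br[C]Br
A6 | alternative 2 | 2-[2,5-bis(benzyloxy)-4-methoxyphenyl]-3-bromo-7,8-dimethoxychromen-4-one | COc1ccc2c(=O)c(Br)c(-c3cc(OCc4ccccc4)c(OC)cc3OCc3ccccc3)oc2c1OC
A7 | alternative 3 | 6-iodo-2,3-dimethoxyphenol | COc1ccc(I)c(O)c1OC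
A8 | alternative 3 | 1,4-bis(benzyloxy)-2-ethynyl-5-methoxybenzene | C#Cc1cc(OCc2ccccc2)c(OC)cc1OCc1ccccc1
A9 | alternative 3 | carbon monoxide | [C-]#[O+]
A10 | alternative 3 | 2-[2,5-bis(benzyloxy)-4-methoxyphenyl]-7,8-dimethoxychromen-4-one | COc1ccc2c(=O)cc(-c3cc(OCc4ccccc4)c(OC)cc3OCc3ccccc3)oc2c1OC
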